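| flask | X | E | temperature | remark | time |
|---|---|---|---|---|---|
| ash | 0.10 M | 0.30 M | 65 °C | run made earlier |  |
| birch | 0.14 M | 0.30 M | 80 °C | run made earlier |  |
| elm | 0.22 M | 0.30 M | 65 °C | run made earlier |  |
| oak | 0.10 M | 0.45 M | 80 °C | run made earlier |  |
| teal | 0.10 M | 0.300 M | 80 °C | everything together at the start | 50 min |
| ochre | 0.10 M | 0.300 M |  | everything together at the start at 60 °C, warmed to 80 °C at 40 min | 50 min |
| amber | 0.10 M | 0.300 M (fed, over 40 min) | 80 °C | all else is in the flask from the start; the feed brings no volume worth counting | 50 min |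
| grey | 0.10 M (fed, over 40 min) | 0.300 M |  | the addition at 60 °C, then warmed to 80 °C; the feed brings no volume worth counting | 50 min |

- ash (time / min: L / %, D / %, X / %): 4.00: 2, 7, 93; 12.0: 3, 14, 77; 20.0: 12, 17, 65; 30.0: 16, 15, 53; 50.0: 29, 12, 40; 60.0: 30, 13, 32
- birch (time / min: L / %, D / %, X / %): 10.0: 14, 13, 61; 20.0: 18, 15, 39; 30.0: 27, 12, 28; 40.0: 28, 11, 22; 50.0: 23, 7, 17; 60.0: 26, 5, 14
- elm (time / min: L / %, D / %, X / %): 10.0: 3, 10, 80; 15.0: 6, 11, 68; 25.0: 12, 14, 64; 40.0: 16, 11, 47; 80.0: 21, 8, 28; 120: 22, 4, 22
- oak (time / min: L / %, D / %, X / %): 12.0: 25, 16, 40; 25.0: 34, 11, 21; 40.0: 25, 4, 9; 50.0: 22, 5, 7; 60.0: 21, 2, 6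

(scatter of a reading: 1.5 percentage points)

- in percentages every species weighs as the X in it: one Z counts as two
- the numbers in the tables scatter by 1.5 percentage points (one standard deviation)
- steps under discussion: E + D -> L; X + D -> Z; E + L -> G; X + E -> D

* the flask with the highest amount of L, in percent of the X charged ("all alike" if they lie within 1.5 percentage points) (teal / ochre / amber / grey / all alike)
* final L, as a percentage of the X charged, in teal
* final L, as a percentage of the X charged, in ochre
* final L, as a percentage of the X charged, in amber
* final L, as a percentage of the X charged, in grey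

- Teal and amber receive equal charges at 80 °C, so you can compare them by the ratio of E to X that D meets.
- Let kL and kZ be the constants of E + D → L and X + D → Z. Their rates, divided, give the branch ratio B (a selectivity factor): B = κ[E]/[X], with κ = kL/kZ. D and time drop out, so B says where D goes, not how far a flask gets.
- Which numbers matter? The constants of X + E → D and E + L → G do not appear in B. Now try κ = 1 at teal's starting ratio of 3.00: D's share going to L is 75.0%. Doubling κ gives 85.7%, and dividing it by two gives 60.0%. The share moves by less than κ does, so a rough κ will do for an estimate of it.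
- For κ itself, take birch, which ran at 80 °C like teal and amber, at 10.0 min. The gap in the balance is 12.0%, which I count as Z, although any G hides there too. One Z holds two X, so, with B taken as steady and L's loss to G ignored, L over Z in percent equals B divided by two. With [X] midway between start and reading and [E] at its charge, the reading gives 0.877 for κ, the branch constant, and it carries the scatter of three readings.
- My reckoning gives B = 2.63 at teal's start. Amber at mid-feed, a later moment, with E counted as the half fed so far and none of it used, and X taken at its charge, has 1.31. On these two estimates I expect amber to lose more D to Z than teal.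
- The forecast names teal, with L at 28.5% in teal, 25% in ochre, 24% in amber and 21% in grey. Of amber it says: “starved E early favours Z and delays L”.

    E + D → L (k = 0.463 L mol⁻¹ min⁻¹, Ea = 52.0 kJ mol⁻¹)
    X + D → Z (k = 0.419 L mol⁻¹ min⁻¹, Ea = 57.0 kJ mol⁻¹)
    E + L → G (k = 0.138 L mol⁻¹ min⁻¹, Ea = 61.0 kJ mol⁻¹)
    X + E → D (k = 0.166 L mol⁻¹ min⁻¹, Ea = 60.0 kJ mol⁻¹)
    (constants at 80 °C)

- Teal ends highest at 29.4%, with amber at 25.8%, ochre at 25.5% and grey at 20.4%. At 50.0 min amber holds Z 24.0% against teal's 20.9%, with X left at 26.2% against 14.7%. With κ, B at 25.0 min is 5.21 in teal and 1.98 in amber.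
- Take grey's recipe with E cut to 0.12 M, carrying κ over unchanged to the cool stage as an assumption. With E and X both taken at their charges, although X is fed in this flask, κ gives L over Z in percent of 0.526. The computed flask holds L 6.07% and Z 8.84%, a ratio of 0.687.

All runs are simulated for substances that don't exist, noise included.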